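## Plan

- **Retrosynthesis:** the five aryl O–benzyl bonds are cut first, then C5–C6 and C6–C7 of ring A, which leaves a trans-4-acetyl-5-methyl-2,3-diaryl-2,3-dihydrofuran and a 3-arylpropanoate ester. Last, O1–C2 and C2–C3 are cut, which leaves a benzylidene acetylacetone and a benzylic sulfonium ylide.
- **Feature used:** in the target, O1–C7a=C3a–C4(OH) of ring A is a vinylogous ester in disguise. C7–C7a–C3a–C4–C5–C6 is therefore a 1,3,5-tricarbonyl chain whose C7a carbonyl is held as the enol ether of the dihydrofuran ring (the acetyl carbons become C4 and C5, the ester carbonyl C6, the ring methyl C7).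
- **Forward:** the Knoevenagel adduct and the chiral sulfonium salt are made, a [4+1] ylide annulation closes the dihydrofuran ring, a one-flask Claisen acylation and vinylogous aldol aromatisation builds ring A, and hydrogenolysis frees the five phenols.
- **Stereochemistry:** C2 and C3 are both set in the [4+1] annulation. The C2-symmetric (2S,5S)-2,5-dimethylthiolane on sulfur gives the absolute sense, and anti addition with invertive ring closure gives the trans relation. No later step touches them.
- **Protecting groups:** benzyl ethers are chosen so that the last step is a neutral hydrogenolysis. A Lewis-acid dealkylation would endanger the C2–O1 benzylic bond next to the 2,4-dioxygenated ring.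

Key step: step 8

Assumption: the ylide of the (2S,5S)-thiolane is taken to meet the Michael acceptor on the same face of its ylide carbon as this class of sulfide does with aldehydes, which makes the oxygen-bearing carbon S. If the sense proved opposite, the enantiomeric diol would be carried through the same steps.

## Route

**Step 1**
Reactants: 1 acetylacetone (pentane-2,4-dione); 2 3,5-bis(benzyloxy)benzaldehyde
Product: 3 3-{[3,5-bis(benzyloxy)phenyl]methylidene}pentane-2,4-dione
Conditions: piperidine (cat.), AcOH (cat.), toluene, reflux, Dean–Stark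
Reagents that add atoms: none
Why: Knoevenagel condensation of an active methylene compound with a non-enolisable aromatic aldehyde, driven by azeotropic removal of water; the two acyl groups are the same, so no alkene isomers arise.

**Step 2**
Reactants: 4 (2R,5R)-hexane-2,5-diol
Product: 5 (2R,5R)-hexane-2,5-diyl dimethanesulfonate
Conditions: MsCl, Et3N, CH2Cl2, 0 °C
Reagents that add atoms: methanesulfonyl chloride, CS(=O)(=O)Cl
Why: O-sulfonylation of the two secondary alcohols takes place at oxygen and leaves both stereocentres as they are.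

**Step 3**
Reactants: 5 (2R,5R)-hexane-2,5-diyl dimethanesulfonate
Product: 6 (2S,5S)-2,5-dimethylthiolane
Conditions: Na2S·9H2O, DMSO, rt
Reagents that add atoms: sodium sulfide, [Na+].[Na+].[S-2]
Why: Double SN2 displacement by sulfide (the second one a 5-exo-tet closure) inverts each carbinol carbon once, so the (R,R)-dimesylate should give the trans (S,S)-thiolane.

**Step 4**
Reactants: 7 2,4-bis(benzyloxy)benzaldehyde
Product: 8 [2,4-bis(benzyloxy)phenyl]methanol
Conditions: NaBH4, MeOH/THF, 0 °C
Reagents that add atoms: none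
Why: Borohydride reduction of an aromatic aldehyde to the benzylic alcohol, with the benzyl ethers inert.

**Step 5**
Reactants: 8 [2,4-bis(benzyloxy)phenyl]methanol; 6 (2S,5S)-2,5-dimethylthiolane
Product: 9 (2S,5S)-1-{[2,4-bis(benzyloxy)phenyl]methyl}-2,5-dimethylthiolan-1-ium tetrafluoroborate
Conditions: 6 (1.5 equiv), HBF4·OEt2 (1.05 equiv), CH2Cl2, −20 → 0 °C; precipitation with Et2O
Reagents that add atoms: tetrafluoroboric acid (diethyl ether complex), [H+].F[B-](F)(F)F
Why: Acid-promoted S-alkylation of a sulfide by a benzylic alcohol through the alkoxy-stabilised benzylic cation, the excess sulfide outrunning Friedel–Crafts self-alkylation; the thiolane is C2-symmetric, so sulfur is not a stereocentre and one salt results.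

**Step 6**
Reactants: 9 (2S,5S)-1-{[2,4-bis(benzyloxy)phenyl]methyl}-2,5-dimethylthiolan-1-ium tetrafluoroborate; 3 3-{[3,5-bis(benzyloxy)phenyl]methylidene}pentane-2,4-dione
Product: 12 1-{(4S,5S)-5-[2,4-bis(benzyloxy)phenyl]-4-[3,5-bis(benzyloxy)phenyl]-2-methyl-4,5-dihydrofuran-3-yl}ethan-1-one, via sulfonium ylide 10 (not isolated), via betaine 11 (not isolated)
Conditions: KN(SiMe3)2 (1.05 equiv), THF, −78 °C; then 3, −78 → −20 °C
Reagents that add atoms: none
Why: Sulfur-ylide [4+1] annulation of an alkylidene 1,3-diketone, in which ylide 10 adds to the benzylidene carbon of 3 to give betaine 11 and the diketonate oxygen then displaces the thiolane in a 5-exo-tet SN2 closure with inversion; the ring methyl groups of the thiolane shield one face of the ylide carbon and so fix the oxygen-bearing carbon as S, and the anti approach of the two aryl groups sets the trans relation and with it the second centre as S.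

**Step 7**
Reactants: 13 methyl 3-(4-hydroxyphenyl)propanoate
Product: 14 methyl 3-[4-(benzyloxy)phenyl]propanoate
Conditions: BnBr, K2CO3, acetone, reflux
Reagents that add atoms: benzyl bromide, BrCc1ccccc1
Why: Williamson etherification of the phenoxide, under which the methyl ester is stable.

**Step 8**
Reactants: 12 1-{(4S,5S)-5-[2,4-bis(benzyloxy)phenyl]-4-[3,5-bis(benzyloxy)phenyl]-2-methyl-4,5-dihydrofuran-3-yl}ethan-1-one; 14 methyl 3-[4-(benzyloxy)phenyl]propanoate
Product: 17 (2S,3S)-2-[2,4-bis(benzyloxy)phenyl]-3-[3,5-bis(benzyloxy)phenyl]-6-{2-[4-(benzyloxy)phenyl]ethyl}-2,3-dihydro-1-benzofuran-4-ol, via diketone 15 (not isolated), via aldol adduct 16 (not isolated)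
Conditions: LiN(iPr)2 (2.2 equiv), THF, −78 °C, 12 added to the base; 14 (1.5 equiv), −78 → 0 °C; then KOt-Bu (3 equiv), t-BuOH, 50 °C; AcOH quench
Reagents that add atoms: none
Why: Proposed new method: LiN(iPr)2 at −78 °C removes a proton from the acetyl methyl group of 12, the kinetic site of a vinylogous ester, and this enolate attacks ester 14 in a crossed Claisen condensation (C5–C6 bond), the second equivalent of base holding the product as the lithium enolate of diketone 15. In KOt-Bu/t-BuOH the diketonate is in equilibrium with the dienolate formed by loss of a proton from the C7 methyl group through the O1–C7a=C3a–C4=O vinylogous ester, C7 adds to the C6 ketone (C6–C7 bond) to give aldol 16, and E1cB loss of water followed by tautomerisation gives the C4 phenol of ring A. The closest known reactions are the Claisen acylation of kinetic vinylogous-ester enolates and the base-mediated aldol aromatisation of 3,5-diketo chains to resorcinols, here joined in one flask on a chain whose third carbonyl (C7a) is masked as the enol ether of the dihydrofuran. Ring A closes by a 6-(enolendo)-exo-trig aldol, made easy because the five-membered ring holds C7 and C4 cis on the C7a=C3a double bond. The only new stereocentre, the carbinol carbon C6 of 16, is uncontrolled and is destroyed on dehydration, while C2 and C3 are kept because neither C–H bond is alpha or gamma to a carbonyl group at any stage. The step needs acylation at the acetyl methyl group and not at C7, which kinetic deprotonation by the hindered amide at low temperature secures, and closure at C6 and not at C7a, which follows because C7a is an enol-ether carbon and not a ketone and attack there would create a quaternary centre.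

**Step 9**
Reactants: 17 (2S,3S)-2-[2,4-bis(benzyloxy)phenyl]-3-[3,5-bis(benzyloxy)phenyl]-6-{2-[4-(benzyloxy)phenyl]ethyl}-2,3-dihydro-1-benzofuran-4-ol
Product: 18 (2S,3S)-2-(2,4-dihydroxyphenyl)-3-(3,5-dihydroxyphenyl)-6-[2-(4-hydroxyphenyl)ethyl]-2,3-dihydro-1-benzofuran-4-ol
Conditions: H2 (1 atm), Pd/C (10 wt%), EtOAc/MeOH, rt, reaction stopped when the last benzyl ether is gone
Reagents that add atoms: none
Why: Heterogeneous hydrogenolysis of the five primary aryl benzyl ethers, which are cleaved much faster than the secondary, ring-held C2–O1 benzylic bond (as in debenzylations of flavans and dihydrobenzofuran neolignans); the molecule holds no alkene and neither stereocentre is touched.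

## Compound list

1 | acetylacetone (pentane-2,4-dione) | CC(=O)CC(C)=O | starting material
2 | 3,5-bis(benzyloxy)benzaldehyde | O=Cc1cc(OCc2ccccc2)cc(OCc2ccccc2)c1 | starting material
3 | 3-{[3,5-bis(benzyloxy)phenyl]methylidene}pentane-2,4-dione | CC(=O)C(=Cc1cc(OCc2ccccc2)cc(OCc2ccccc2)c1)C(C)=O | intermediate
4 | (2R,5R)-hexane-2,5-diol | C[C@@H](O)CC[C@@H](C)O | starting material
5 | (2R,5R)-hexane-2,5-diyl dimethanesulfonate | C[C@@H](OS(C)(=O)=O)CC[C@@H](C)OS(C)(=O)=O | intermediate
6 | (2S,5S)-2,5-dimethylthiolane (recovered in step 6) | C[C@H]1CC[C@H](C)S1 | intermediate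
7 | 2,4-bis(benzyloxy)benzaldehyde | O=Cc1ccc(OCc2ccccc2)cc1OCc1ccccc1 | starting material
8 | [2,4-bis(benzyloxy)phenyl]methanol | OCc1ccc(OCc2ccccc2)cc1OCc1ccccc1 | intermediate
9 | (2S,5S)-1-{[2,4-bis(benzyloxy)phenyl]methyl}-2,5-dimethylthiolan-1-ium tetrafluoroborate | C[C@H]1CC[C@H](C)[S+]1Cc1ccc(OCc2ccccc2)cc1OCc1ccccc1.F[B-](F)(F)F | intermediate
10 | [2,4-bis(benzyloxy)phenyl][(2S,5S)-2,5-dimethylthiolan-1-ium-1-yl]methanide (sulfonium ylide, not isolated) | C[C@H]1CC[C@H](C)[S+]1[CH-]c1ccc(OCc2ccccc2)cc1OCc1ccccc1 | intermediate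
11 | 3-{(1S,2R)-2-[2,4-bis(benzyloxy)phenyl]-1-[3,5-bis(benzyloxy)phenyl]-2-[(2S,5S)-2,5-dimethylthiolan-1-ium-1-yl]ethyl}-4-oxopent-2-en-2-olate (betaine, not isolated) | C[C@H]1CC[C@H](C)[S+]1[C@@H](c1ccc(OCc2ccccc2)cc1OCc1ccccc1)[C@H](C(C(C)=O)=C(C)[O-])c1cc(OCc2ccccc2)cc(OCc2ccccc2)c1 | intermediate
12 | 1-{(4S,5S)-5-[2,4-bis(benzyloxy)phenyl]-4-[3,5-bis(benzyloxy)phenyl]-2-methyl-4,5-dihydrofuran-3-yl}ethan-1-one (trans) | CC(=O)C1=C(C)O[C@H](c2ccc(OCc3ccccc3)cc2OCc2ccccc2)[C@H]1c1cc(OCc2ccccc2)cc(OCc2ccccc2)c1 | intermediate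
13 | methyl 3-(4-hydroxyphenyl)propanoate | COC(=O)CCc1ccc(O)cc1 | starting material
14 | methyl 3-[4-(benzyloxy)phenyl]propanoate | COC(=O)CCc1ccc(OCc2ccccc2)cc1 | intermediate
15 | 1-{(4S,5S)-5-[2,4-bis(benzyloxy)phenyl]-4-[3,5-bis(benzyloxy)phenyl]-2-methyl-4,5-dihydrofuran-3-yl}-5-[4-(benzyloxy)phenyl]pentane-1,3-dione (formed as its lithium enolate, not isolated) | O=C(CCc1ccc(OCc2ccccc2)cc1)CC(=O)C1=C(C)O[C@H](c2ccc(OCc3ccccc3)cc2OCc2ccccc2)[C@H]1c1cc(OCc2ccccc2)cc(OCc2ccccc2)c1 | intermediate
16 | (2S,3S)-2-[2,4-bis(benzyloxy)phenyl]-3-[3,5-bis(benzyloxy)phenyl]-6-{2-[4-(benzyloxy)phenyl]ethyl}-6-hydroxy-3,5,6,7-tetrahydro-1-benzofuran-4(2H)-one (both C6 epimers, not isolated) | C12=C(CC(O)(CCc3ccc(OCc4ccccc4)cc3)CC1=O)O[C@H](c1ccc(OCc3ccccc3)cc1OCc1ccccc1)[C@H]2c1cc(OCc2ccccc2)cc(OCc2ccccc2)c1 | intermediate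
17 | (2S,3S)-2-[2,4-bis(benzyloxy)phenyl]-3-[3,5-bis(benzyloxy)phenyl]-6-{2-[4-(benzyloxy)phenyl]ethyl}-2,3-dihydro-1-benzofuran-4-ol | c1ccccc1COc1ccc(CCc2cc(O)c3c(c2)O[C@H](c2ccc(OCc4ccccc4)cc2OCc2ccccc2)[C@H]3c2cc(OCc4ccccc4)cc(OCc4ccccc4)c2)cc1 | intermediate
18 | (2S,3S)-2-(2,4-dihydroxyphenyl)-3-(3,5-dihydroxyphenyl)-6-[2-(4-hydroxyphenyl)ethyl]-2,3-dihydro-1-benzofuran-4-ol | Oc1ccc(CCc2cc(O)c3c(c2)O[C@H](c2ccc(O)cc2O)[C@H]3c2cc(O)cc(O)c2)cc1 | target

## Step count and risks

Total step count: 9. Longest linear sequence: 6 steps (2, 3, 5, 6, 8, 9).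

**Steps most likely to fail**

1. **Step 8.** What may go wrong:
   - the crossed Claisen may be outrun by self-condensation of the ester, or by proton transfer that moves the enolate from the acetyl group to C7;
   - the diketonate may then fail to reach its C7-dienolate tautomer and be cleaved by retro-Claisen attack;
   - the chain may close the other way, with the side-chain methylene adding to C7a and the ring alkoxide lost.

   The fallback uses known chemistry throughout. It brings ring A in as a cyclohexane-1,3-dione and annulates the dihydrofuran onto it; it sets out from ester 14, aldehyde 2 and salt 9 and comes back to the route at 17.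
   - Reduction of 14 with iBu2AlH (toluene, −78 °C) should give 3-[4-(benzyloxy)phenyl]propanal F1.
   - Wittig olefination with 1-(triphenylphosphoranylidene)propan-2-one should give (E)-6-[4-(benzyloxy)phenyl]hex-3-en-2-one F2.
   - Michael addition of diethyl malonate and Dieckmann closure (NaOEt, EtOH, reflux) should give ethyl 6-{2-[4-(benzyloxy)phenyl]ethyl}-2,4-dioxocyclohexane-1-carboxylate F3.
   - Saponification with decarboxylation (aq NaOH, then HCl, warm) should give 5-{2-[4-(benzyloxy)phenyl]ethyl}cyclohexane-1,3-dione F4.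
   - Knoevenagel condensation of F4 with 2 (piperidine cat., CH2Cl2) should give 2-{[3,5-bis(benzyloxy)phenyl]methylidene}-5-{2-[4-(benzyloxy)phenyl]ethyl}cyclohexane-1,3-dione F5.
   - F5 is trapped in the same flask by ylide 10 (from 9 and Cs2CO3) in the [4+1] annulation, which is best known on cyclic 1,3-diones. This should give (2S,3S)-2-[2,4-bis(benzyloxy)phenyl]-3-[3,5-bis(benzyloxy)phenyl]-6-{2-[4-(benzyloxy)phenyl]ethyl}-3,5,6,7-tetrahydro-1-benzofuran-4(2H)-one F6; both C6 epimers serve.
   - Kinetic enolisation at C5 and silylation (LiN(iPr)2, Me3SiCl, THF, −78 °C) should give {[(2S,3S)-2-[2,4-bis(benzyloxy)phenyl]-3-[3,5-bis(benzyloxy)phenyl]-6-{2-[4-(benzyloxy)phenyl]ethyl}-2,3,6,7-tetrahydro-1-benzofuran-4-yl]oxy}trimethylsilane F7.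
   - Saegusa–Ito oxidation with Pd(OAc)2 (divalent palladium) in MeCN introduces the C5–C6 double bond, whereupon the ring aromatises to phenol 17.

2. **Step 6.** What may go wrong:
   - facial selectivity at the ylide carbon or at the acceptor may be poor, giving low enantiomeric purity or a cis/trans mixture;
   - the electron-rich benzylic sulfonium group may ionise before or after ylide formation;
   - the ylide may undergo Sommelet–Hauser rearrangement.

   The fallback gives up reagent control and builds the same ring by a radical route followed by resolution; it sets out from alcohol 8, aldehyde 2 and acetylacetone 1 and comes back at 12.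
   - 8 with PPh3·HBr (MeCN, reflux) should give {[2,4-bis(benzyloxy)phenyl]methyl}triphenylphosphonium bromide F8.
   - Wittig reaction with 2 (KOt-Bu, THF) should give (E)-2,4-bis(benzyloxy)-1-{2-[3,5-bis(benzyloxy)phenyl]ethenyl}benzene F9; any Z isomer converges in the next step.
   - Oxidative [3+2] annulation of F9 with 1 and Mn(OAc)3·2H2O (trivalent manganese) in AcOH at 70 °C follows. The diketone radical should add to the alkene carbon remote from the 2,4-dialkoxyphenyl ring, the benzylic radical is oxidised to the cation, and the enol oxygen closes to the trans dihydrofuran.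
   - The product forms as 12 together with its enantiomer 1-{(4R,5R)-5-[2,4-bis(benzyloxy)phenyl]-4-[3,5-bis(benzyloxy)phenyl]-2-methyl-4,5-dihydrofuran-3-yl}ethan-1-one F10.
   - Preparative chromatography on a chiral stationary phase then delivers 12.

3. **Step 5.** What may go wrong:
   - the benzylic cation may alkylate another electron-rich arene ring (oligomerisation) before the sulfide traps it;
   - the salt may dissociate again on isolation.

   The fallback avoids free acid; it sets out from 8 and comes back at 9.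
   - 8 is converted with SOCl2 and pyridine (CH2Cl2, −20 °C) into 2,4-bis(benzyloxy)-1-(chloromethyl)benzene F11.
   - F11 is used crude to alkylate thiolane 6 in the presence of AgBF4 (CH2Cl2, 0 °C), the silver salt removing chloride as the sulfonium tetrafluoroborate forms.

## Further compounds

F1 | step 8 | 3-[4-(benzyloxy)phenyl]propanal | O=CCCc1ccc(OCc2ccccc2)cc1
F2 | step 8 | (E)-6-[4-(benzyloxy)phenyl]hex-3-en-2-one | CC(=O)/C=C/CCc1ccc(OCc2ccccc2)cc1
F3 | step 8 | ethyl 6-{2-[4-(benzyloxy)phenyl]ethyl}-2,4-dioxocyclohexane-1-carboxylate (stereoisomer mixture) | CCOC(=O)C1C(=O)CC(=O)CC1CCc1ccc(OCc2ccccc2)cc1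
F4 | step 8 | 5-{2-[4-(benzyloxy)phenyl]ethyl}cyclohexane-1,3-dione | O=C1CC(=O)CC(CCc2ccc(OCc3ccccc3)cc2)C1
F5 | step 8 | 2-{[3,5-bis(benzyloxy)phenyl]methylidene}-5-{2-[4-(benzyloxy)phenyl]ethyl}cyclohexane-1,3-dione (racemic, transient) | O=C1CC(CCc2ccc(OCc3ccccc3)cc2)CC(=O)C1=Cc1cc(OCc2ccccc2)cc(OCc2ccccc2)c1
F6 | step 8 | (2S,3S)-2-[2,4-bis(benzyloxy)phenyl]-3-[3,5-bis(benzyloxy)phenyl]-6-{2-[4-(benzyloxy)phenyl]ethyl}-3,5,6,7-tetrahydro-1-benzofuran-4(2H)-one (both C6 epimers) | C12=C(CC(CCc3ccc(OCc4ccccc4)cc3)CC1=O)O[C@H](c1ccc(OCc3ccccc3)cc1OCc1ccccc1)[C@H]2c1cc(OCc2ccccc2)cc(OCc2ccccc2)c1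
F7 | step 8 | {[(2S,3S)-2-[2,4-bis(benzyloxy)phenyl]-3-[3,5-bis(benzyloxy)phenyl]-6-{2-[4-(benzyloxy)phenyl]ethyl}-2,3,6,7-tetrahydro-1-benzofuran-4-yl]oxy}trimethylsilane (both C6 epimers) | C12=C(CC(CCc3ccc(OCc4ccccc4)cc3)C=C1O[Si](C)(C)C)O[C@H](c1ccc(OCc3ccccc3)cc1OCc1ccccc1)[C@H]2c1cc(OCc2ccccc2)cc(OCc2ccccc2)c1
F8 | step 6 | {[2,4-bis(benzyloxy)phenyl]methyl}triphenylphosphonium bromide | [Br-].c1ccccc1[P+](c1ccccc1)(c1ccccc1)Cc1ccc(OCc2ccccc2)cc1OCc1ccccc1
F9 | step 6 | (E)-2,4-bis(benzyloxy)-1-{2-[3,5-bis(benzyloxy)phenyl]ethenyl}benzene | c1ccccc1COc1ccc(/C=C/c2cc(OCc3ccccc3)cc(OCc3ccccc3)c2)c(OCc2ccccc2)c1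
F10 | step 6 | 1-{(4R,5R)-5-[2,4-bis(benzyloxy)phenyl]-4-[3,5-bis(benzyloxy)phenyl]-2-methyl-4,5-dihydrofuran-3-yl}ethan-1-one | CC(=O)C1=C(C)O[C@@H](c2ccc(OCc3ccccc3)cc2OCc2ccccc2)[C@@H]1c1cc(OCc2ccccc2)cc(OCc2ccccc2)c1
F11 | step 5 | 2,4-bis(benzyloxy)-1-(chloromethyl)benzene | ClCc1ccc(OCc2ccccc2)cc1OCc1ccccc1
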